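**Plan**

1. Locants used below: ring B is the cyclohexane of the target, with C1 (quaternary carbon), C2 (CH), C3 (alkylidene carbon), C4, C5 and C6 (carbinol carbon); C7 is the CH2OH carbon on C1; C8–C10 are the 3-hydroxypropyl chain on C2.
2. Retrosynthesis: the enal goes back to the allylic alcohol and the triene arm is cut at its two conjugated C=C bonds (two Wittig reactions). C7 and C10 are two cis primary carbinol carbons, so they are rejoined as a C7=C10 alkene. The target is then the seco form of a cis-fused bicycle in which ring A (C1, C2, C8, C9, C10, C7) plus C6 are the seven carbons of benzoic acid.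
3. Ring B is cut at C5–C6 (alkyl–acyl) and C2–C3 (ring CH–alkenyl). The fragments are acid chloride 11 (from Birch-alkylated benzoic acid) and iodoalkenyl iodide 7.
4. Forward: 7 (steps 1–5) and 11 (steps 6–7) are joined in step 8, which closes ring B on the temporary ring A. Then methyl addition at C6, reduction and oxidative opening of ring A to the C7 and C10 carbinols, two Wittig reactions on the arm, desilylation and allylic oxidation.
5. Stereochemistry: the (Z) exocyclic alkene comes from a chelate-controlled anti-carbomagnesiation and is carried through with retention. C1 and C2 are set together by a ligand-controlled, cis-selective Heck desymmetrisation of the prochiral cyclohexa-2,5-diene. C6 comes from substrate-controlled methyl addition, and the (E) alkenes of the arm from the Wittig steps.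

Key step: step 8

Abbreviations: TBS = tert-butyldimethylsilyl, TBDPS = tert-butyldiphenylsilyl, oxan-2-yl = tetrahydropyran-2-yl.
Assumption: (R)-BINAP is taken to select the enantiotopic ring alkene that leads to the (4aR,8aR) bicycle 14; if the opposite sense is found, (S)-BINAP is used.

Step 1
Reactants: 1 2-(but-3-yn-1-yloxy)oxane
Product: 2 5-(oxan-2-yloxy)pent-2-yn-1-ol
Conditions: n-BuLi, THF, −78 °C; (CH2O)n, −78 °C → rt; H2O
Reagents that add atoms: paraformaldehyde (formaldehyde unit), C=O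
Why: Addition of the lithium acetylide to formaldehyde should give the propargylic alcohol that directs the next step.

Step 2
Reactants: 2 5-(oxan-2-yloxy)pent-2-yn-1-ol
Product: 4 (2Z)-3-iodo-2-methyl-5-(oxan-2-yloxy)pent-2-en-1-ol, via cyclic alkenylmagnesium alkoxide 3 (not isolated)
Conditions: MeMgBr (4 equiv), CuI (10 mol%), THF, −20 °C → rt; then I2, −78 → 0 °C
Reagents that add atoms: methylmagnesium bromide, C[Mg]Br; iodine, II
Why: Copper-catalysed anti-carbomagnesiation of a 2-alkyn-1-ol puts methyl on C-2 and magnesium on C-3 inside a five-membered alkoxide chelate, so iodinolysis with retention should give the iodide with iodine cis to CH2OH, which fixes the geometry of the exocyclic alkene of the target.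

Step 3
Reactants: 4 (2Z)-3-iodo-2-methyl-5-(oxan-2-yloxy)pent-2-en-1-ol
Product: 5 tert-butyl{[(2Z)-3-iodo-2-methyl-5-(oxan-2-yloxy)pent-2-en-1-yl]oxy}diphenylsilane
Conditions: TBDPSCl, imidazole, DMF, rt
Reagents that add atoms: tert-butyl(chloro)diphenylsilane, CC(C)(C)[Si](Cl)(c1ccccc1)c1ccccc1
Why: Standard silylation of the primary allylic alcohol should give an ether that lasts until step 17.

Step 4
Reactants: 5 tert-butyl{[(2Z)-3-iodo-2-methyl-5-(oxan-2-yloxy)pent-2-en-1-yl]oxy}diphenylsilane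
Product: 6 (3Z)-5-(TBDPS-oxy)-3-iodo-4-methylpent-3-en-1-ol
Conditions: PPTS (cat.), MeOH, 40 °C
Reagents that add atoms: none
Why: Acid-catalysed transacetalisation should remove the tetrahydropyranyl group while the TBDPS ether stays.

Step 5
Reactants: 6 (3Z)-5-(TBDPS-oxy)-3-iodo-4-methylpent-3-en-1-ol
Product: 7 tert-butyl{[(2Z)-3,5-diiodo-2-methylpent-2-en-1-yl]oxy}diphenylsilane
Conditions: I2, PPh3, imidazole, CH2Cl2, 0 °C → rt
Reagents that add atoms: iodine, II
Why: The Appel reaction should turn the primary alcohol into the primary iodide without touching the alkenyl iodide.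

Step 6
Reactants: 8 benzoic acid; 9 (3-bromopropoxy)(tert-butyl)dimethylsilane
Product: 10 1-[3-(TBS-oxy)propyl]cyclohexa-2,5-diene-1-carboxylic acid
Conditions: Li, NH3(l)/THF, −78 °C; then 9, −78 → −33 °C; aq. NaH2PO4 to pH 4
Reagents that add atoms: none
Why: Birch reduction–alkylation of benzoate should alkylate the dienyl carboxylate dianion at the ipso carbon and give an achiral diene whose two ring alkenes are enantiotopic.

Step 7
Reactants: 10 1-[3-(TBS-oxy)propyl]cyclohexa-2,5-diene-1-carboxylic acid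
Product: 11 1-[3-(TBS-oxy)propyl]cyclohexa-2,5-diene-1-carbonyl chloride
Conditions: 1-chloro-N,N,2-trimethylprop-1-en-1-amine, CH2Cl2, 0 °C → rt
Reagents that add atoms: 1-chloro-N,N,2-trimethylprop-1-en-1-amine, CC(C)=C(Cl)N(C)C
Why: The α-chloroenamine should give the acid chloride under neutral conditions, which protects the silyl ether and the acid-sensitive 1,4-diene.

Step 8
Reactants: 7 tert-butyl{[(2Z)-3,5-diiodo-2-methylpent-2-en-1-yl]oxy}diphenylsilane; 11 1-[3-(TBS-oxy)propyl]cyclohexa-2,5-diene-1-carbonyl chloride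
Product: 14 (4Z,4aR,8aR)-4-[1-(TBDPS-oxy)propan-2-ylidene]-8a-[3-(TBS-oxy)propyl]-3,4,4a,8a-tetrahydronaphthalen-1(2H)-one, via alkylzinc iodide 12 (not isolated), via keto alkenyl iodide 13 (not isolated)
Conditions: 7 (1.2 equiv), Zn dust, LiCl, THF, 30 °C; then 11, Pd2(dba)3 (2.5 mol%), (R)-BINAP (6 mol%), THF, 0 °C; then Ag3PO4 (3 equiv), NMP, 60 °C
Reagents that add atoms: none
Why: Proposed new method: one zerovalent palladium/(R)-BINAP catalyst is asked to run two cycles in the same flask, first an acyl Negishi coupling of alkylzinc 12 with acid chloride 11 (oxidative addition to the C(O)–Cl bond at 0 °C should be far faster than to the hindered tetrasubstituted alkenyl iodide) to join C5 to C6, then, after Ag3PO4 is added and the mixture warmed, oxidative addition to the alkenyl iodide and a cationic Heck cyclisation that joins C3 to C2. The closest known reaction types are the palladium-catalysed acylation of alkylzinc halides with acid chlorides and the BINAP-controlled asymmetric Heck desymmetrisation of 1-substituted cyclohexa-2,5-dienes that carry a tethered alkenyl iodide; running both under one chiral catalyst is the untested part. Ring B closes by a 6-exo-trig syn migratory insertion onto ring A, so the ring fusion can only be cis. The ligand chooses between the two enantiotopic ring alkenes and so sets the quaternary carbon C1 and the neighbouring C2 together, while the alkenyl–palladium bond reacts with retention and carries the (Z) geometry of 7 into the exocyclic alkene. The step needs chemoselectivity (acyl chloride before alkenyl iodide, zinc insertion only at the primary iodide), regioselectivity (6-exo, not 7-endo) and β-hydride elimination away from the new stereocentre; these should be secured by the low temperature of the first stage, by the four-atom tether on the quaternary carbon and by the ring, which offers only the syn hydrogen of the ring CH2 for elimination.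

Step 9
Reactants: 14 (4Z,4aR,8aR)-4-[1-(TBDPS-oxy)propan-2-ylidene]-8a-[3-(TBS-oxy)propyl]-3,4,4a,8a-tetrahydronaphthalen-1(2H)-one
Product: 15 (1S,4Z,4aR,8aR)-4-[1-(TBDPS-oxy)propan-2-ylidene]-8a-[3-(TBS-oxy)propyl]-1-methyl-1,2,3,4,4a,8a-hexahydronaphthalen-1-ol
Conditions: MeLi, CeCl3, THF, −78 °C; H2O
Reagents that add atoms: methyllithium, [Li]C
Why: Organocerium 1,2-addition should avoid enolisation, and the ring-A carbon on C2 (held axial on ring B by allylic 1,3-strain with the exocyclic alkene) blocks the axial path, so methyl should enter equatorially from the convex face and leave the hydroxyl trans to the 8a side chain.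

Step 10
Reactants: 15 (1S,4Z,4aR,8aR)-4-[1-(TBDPS-oxy)propan-2-ylidene]-8a-[3-(TBS-oxy)propyl]-1-methyl-1,2,3,4,4a,8a-hexahydronaphthalen-1-ol
Product: 16 (1S,4Z,4aR,8aR)-4-[1-(TBDPS-oxy)propan-2-ylidene]-8a-[3-(TBS-oxy)propyl]-1-methyl-1,2,3,4,4a,5,6,8a-octahydronaphthalen-1-ol
Conditions: TsNHNH2, NaOAc, DME/H2O, 85 °C
Reagents that add atoms: none
Why: Diimide reduction should take the ring-A alkene next to the tertiary ring-fusion CH faster than the one next to the quaternary carbon and should leave the tetrasubstituted alkene alone.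

Step 11
Reactants: 16 (1S,4Z,4aR,8aR)-4-[1-(TBDPS-oxy)propan-2-ylidene]-8a-[3-(TBS-oxy)propyl]-1-methyl-1,2,3,4,4a,5,6,8a-octahydronaphthalen-1-ol
Product: 18 (1S,2S,3R,4Z)-4-[1-(TBDPS-oxy)propan-2-ylidene]-2-[3-(TBS-oxy)propyl]-2-(hydroxymethyl)-3-(3-hydroxypropyl)-1-methylcyclohexan-1-ol, via seco-dialdehyde 17 (not isolated)
Conditions: OsO4 (2 mol%), NaIO4, 2,6-lutidine, dioxane/H2O, rt; then NaBH4, MeOH, 0 °C
Reagents that add atoms: osmium tetroxide (catalytic oxygen carrier), O=[Os](=O)(=O)=O; sodium periodate (stoichiometric oxidant), [Na+].[O-]I(=O)(=O)=O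
Why: Lemieux–Johnson cleavage of the only unhindered disubstituted alkene followed by borohydride reduction should open ring A and release the hydroxymethyl group on C1 and the hydroxypropyl chain on C2, cis by construction.

Step 12
Reactants: 18 (1S,2S,3R,4Z)-4-[1-(TBDPS-oxy)propan-2-ylidene]-2-[3-(TBS-oxy)propyl]-2-(hydroxymethyl)-3-(3-hydroxypropyl)-1-methylcyclohexan-1-ol
Product: 19 (1S,2S,3R,4Z)-2-[(TBDPS-oxy)methyl]-3-[3-(TBDPS-oxy)propyl]-4-[1-(TBDPS-oxy)propan-2-ylidene]-2-[3-(TBS-oxy)propyl]-1-methylcyclohexan-1-ol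
Conditions: TBDPSCl, imidazole, DMAP (cat.), DMF, 40 °C
Reagents that add atoms: tert-butyl(chloro)diphenylsilane, CC(C)(C)[Si](Cl)(c1ccccc1)c1ccccc1
Why: Silylation should cap the two primary hydroxyls, while the hindered tertiary alcohol stays free.

Step 13
Reactants: 19 (1S,2S,3R,4Z)-2-[(TBDPS-oxy)methyl]-3-[3-(TBDPS-oxy)propyl]-4-[1-(TBDPS-oxy)propan-2-ylidene]-2-[3-(TBS-oxy)propyl]-1-methylcyclohexan-1-ol
Product: 20 (1S,2S,3R,4Z)-2-[(TBDPS-oxy)methyl]-3-[3-(TBDPS-oxy)propyl]-4-[1-(TBDPS-oxy)propan-2-ylidene]-2-(3-hydroxypropyl)-1-methylcyclohexan-1-ol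
Conditions: CSA (cat.), MeOH/CH2Cl2, 0 °C
Reagents that add atoms: none
Why: Acid-catalysed methanolysis should cleave the primary TBS ether selectively in the presence of the three TBDPS ethers.

Step 14
Reactants: 20 (1S,2S,3R,4Z)-2-[(TBDPS-oxy)methyl]-3-[3-(TBDPS-oxy)propyl]-4-[1-(TBDPS-oxy)propan-2-ylidene]-2-(3-hydroxypropyl)-1-methylcyclohexan-1-ol
Product: 21 (1S,2S,3R,4Z)-2-[(TBDPS-oxy)methyl]-3-[3-(TBDPS-oxy)propyl]-4-[1-(TBDPS-oxy)propan-2-ylidene]-1-methyl-2-(3-oxopropyl)cyclohexan-1-ol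
Conditions: DMP, CH2Cl2, 0 °C → rt
Reagents that add atoms: none
Why: Dess–Martin oxidation should give the aldehyde from the only primary alcohol and leave the tertiary alcohol untouched.

Step 15
Reactants: 21 (1S,2S,3R,4Z)-2-[(TBDPS-oxy)methyl]-3-[3-(TBDPS-oxy)propyl]-4-[1-(TBDPS-oxy)propan-2-ylidene]-1-methyl-2-(3-oxopropyl)cyclohexan-1-ol; 22 2-(triphenyl-λ5-phosphanylidene)propanal
Product: 23 (1S,2S,3R,4Z)-2-[(TBDPS-oxy)methyl]-3-[3-(TBDPS-oxy)propyl]-4-[1-(TBDPS-oxy)propan-2-ylidene]-1-methyl-2-[(3E)-4-methyl-5-oxopent-3-en-1-yl]cyclohexan-1-ol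
Conditions: PhMe, 90 °C
Reagents that add atoms: none
Why: A Wittig reaction with the stabilised formyl ylide should give the (E)-2-methyl enal.

Step 16
Reactants: 23 (1S,2S,3R,4Z)-2-[(TBDPS-oxy)methyl]-3-[3-(TBDPS-oxy)propyl]-4-[1-(TBDPS-oxy)propan-2-ylidene]-1-methyl-2-[(3E)-4-methyl-5-oxopent-3-en-1-yl]cyclohexan-1-ol; 24 (2E)-1-bromo-3,7-dimethylocta-2,6-diene (geranyl bromide)
Product: 27 (1S,2S,3R,4Z)-2-[(TBDPS-oxy)methyl]-3-[3-(TBDPS-oxy)propyl]-4-[1-(TBDPS-oxy)propan-2-ylidene]-1-methyl-2-[(3E,5E,7E)-4,8,12-trimethyltrideca-3,5,7,11-tetraen-1-yl]cyclohexan-1-ol, via geranyltributylphosphonium bromide 25 (not isolated), via geranylidenetributylphosphorane 26 (not isolated)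
Conditions: 24, PBu3, THF, rt; n-BuLi, −78 °C; then 23 (ylide 2.5 equiv), −78 °C → rt
Reagents that add atoms: none
Why: A Wittig reaction of an allylic trialkylphosphonium ylide with the enal should give the new disubstituted alkene with (E) geometry and complete the conjugated triene, the excess ylide covering the free tertiary hydroxyl.

Step 17
Reactants: 27 (1S,2S,3R,4Z)-2-[(TBDPS-oxy)methyl]-3-[3-(TBDPS-oxy)propyl]-4-[1-(TBDPS-oxy)propan-2-ylidene]-1-methyl-2-[(3E,5E,7E)-4,8,12-trimethyltrideca-3,5,7,11-tetraen-1-yl]cyclohexan-1-ol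
Product: 28 (1S,2S,3R,4Z)-2-(hydroxymethyl)-4-(1-hydroxypropan-2-ylidene)-3-(3-hydroxypropyl)-1-methyl-2-[(3E,5E,7E)-4,8,12-trimethyltrideca-3,5,7,11-tetraen-1-yl]cyclohexan-1-ol
Conditions: TBAF, THF, rt
Reagents that add atoms: none
Why: Fluoride should remove the three TBDPS ethers without affecting the polyene.

Step 18
Reactants: 28 (1S,2S,3R,4Z)-2-(hydroxymethyl)-4-(1-hydroxypropan-2-ylidene)-3-(3-hydroxypropyl)-1-methyl-2-[(3E,5E,7E)-4,8,12-trimethyltrideca-3,5,7,11-tetraen-1-yl]cyclohexan-1-ol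
Product: 29 CNP0179699.2, (2Z)-2-[(2R,3S,4S)-4-hydroxy-3-(hydroxymethyl)-2-(3-hydroxypropyl)-4-methyl-3-[(3E,5E,7E)-4,8,12-trimethyltrideca-3,5,7,11-tetraen-1-yl]cyclohexylidene]propanal
Conditions: MnO2, CH2Cl2, rt
Reagents that add atoms: none
Why: Manganese dioxide should oxidise only the allylic primary alcohol to the enal, with the alkene geometry and the other three hydroxyls unchanged.

**Compound list**

1 | 2-(but-3-yn-1-yloxy)oxane (racemic acetal) | C#CCCOC1CCCCO1 | starting material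
2 | 5-(oxan-2-yloxy)pent-2-yn-1-ol | OCC#CCCOC1CCCCO1 | intermediate
3 | 4-methyl-3-[2-(oxan-2-yloxy)ethyl]-2,5-dihydro-1,2-oxamagnesole | CC1=C(CCOC2CCCCO2)[Mg]OC1 | intermediate
4 | (2Z)-3-iodo-2-methyl-5-(oxan-2-yloxy)pent-2-en-1-ol | OC/C(C)=C(\I)CCOC1CCCCO1 | intermediate
5 | tert-butyl{[(2Z)-3-iodo-2-methyl-5-(oxan-2-yloxy)pent-2-en-1-yl]oxy}diphenylsilane | CC(C)(C)[Si](c1ccccc1)(c1ccccc1)OC/C(C)=C(\I)CCOC1CCCCO1 | intermediate
6 | (3Z)-5-(TBDPS-oxy)-3-iodo-4-methylpent-3-en-1-ol | CC(C)(C)[Si](c1ccccc1)(c1ccccc1)OC/C(C)=C(\I)CCO | intermediate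
7 | tert-butyl{[(2Z)-3,5-diiodo-2-methylpent-2-en-1-yl]oxy}diphenylsilane | CC(C)(C)[Si](c1ccccc1)(c1ccccc1)OC/C(C)=C(\I)CCI | intermediate
8 | benzoic acid | OC(=O)c1ccccc1 | starting material
9 | (3-bromopropoxy)(tert-butyl)dimethylsilane | CC(C)(C)[Si](C)(C)OCCCBr | starting material
10 | 1-[3-(TBS-oxy)propyl]cyclohexa-2,5-diene-1-carboxylic acid | CC(C)(C)[Si](C)(C)OCCCC1(C=CCC=C1)C(=O)O | intermediate
11 | 1-[3-(TBS-oxy)propyl]cyclohexa-2,5-diene-1-carbonyl chloride | CC(C)(C)[Si](C)(C)OCCCC1(C=CCC=C1)C(Cl)=O | intermediate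
12 | [(3Z)-5-(TBDPS-oxy)-3-iodo-4-methylpent-3-en-1-yl](iodo)zinc | CC(C)(C)[Si](c1ccccc1)(c1ccccc1)OC/C(C)=C(\I)CC[Zn]I | intermediate
13 | (4Z)-6-(TBDPS-oxy)-1-{1-[3-(TBS-oxy)propyl]cyclohexa-2,5-dien-1-yl}-4-iodo-5-methylhex-4-en-1-one | CC(C)(C)[Si](C)(C)OCCCC1(C=CCC=C1)C(=O)CC/C(I)=C(\C)CO[Si](c1ccccc1)(c1ccccc1)C(C)(C)C | intermediate
14 | (4Z,4aR,8aR)-4-[1-(TBDPS-oxy)propan-2-ylidene]-8a-[3-(TBS-oxy)propyl]-3,4,4a,8a-tetrahydronaphthalen-1(2H)-one (cis-fused; 4a-H and the 8a side chain on the same face) | CC(C)(C)[Si](C)(C)OCCC[C@@]1(C=CC=C2)[C@H]2/C(=C(/C)CO[Si](c3ccccc3)(c3ccccc3)C(C)(C)C)CCC1=O | intermediate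
15 | (1S,4Z,4aR,8aR)-4-[1-(TBDPS-oxy)propan-2-ylidene]-8a-[3-(TBS-oxy)propyl]-1-methyl-1,2,3,4,4a,8a-hexahydronaphthalen-1-ol (hydroxyl trans to the 8a side chain) | CC(C)(C)[Si](C)(C)OCCC[C@@]1(C=CC=C2)[C@H]2/C(=C(/C)CO[Si](c3ccccc3)(c3ccccc3)C(C)(C)C)CC[C@]1(C)O | intermediate
16 | (1S,4Z,4aR,8aR)-4-[1-(TBDPS-oxy)propan-2-ylidene]-8a-[3-(TBS-oxy)propyl]-1-methyl-1,2,3,4,4a,5,6,8a-octahydronaphthalen-1-ol | CC(C)(C)[Si](C)(C)OCCC[C@@]1(C=CCC2)[C@H]2/C(=C(/C)CO[Si](c3ccccc3)(c3ccccc3)C(C)(C)C)CC[C@]1(C)O | intermediate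
17 | (1S,2R,3R,4Z)-4-[1-(TBDPS-oxy)propan-2-ylidene]-2-[3-(TBS-oxy)propyl]-2-formyl-1-methyl-3-(3-oxopropyl)cyclohexan-1-ol | CC(C)(C)[Si](C)(C)OCCC[C@@]1(C=O)[C@H](CCC=O)/C(=C(/C)CO[Si](c2ccccc2)(c2ccccc2)C(C)(C)C)CC[C@]1(C)O | intermediate
18 | (1S,2S,3R,4Z)-4-[1-(TBDPS-oxy)propan-2-ylidene]-2-[3-(TBS-oxy)propyl]-2-(hydroxymethyl)-3-(3-hydroxypropyl)-1-methylcyclohexan-1-ol | CC(C)(C)[Si](C)(C)OCCC[C@@]1(CO)[C@H](CCCO)/C(=C(/C)CO[Si](c2ccccc2)(c2ccccc2)C(C)(C)C)CC[C@]1(C)O | intermediate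
19 | (1S,2S,3R,4Z)-2-[(TBDPS-oxy)methyl]-3-[3-(TBDPS-oxy)propyl]-4-[1-(TBDPS-oxy)propan-2-ylidene]-2-[3-(TBS-oxy)propyl]-1-methylcyclohexan-1-ol | CC(C)(C)[Si](C)(C)OCCC[C@@]1(CO[Si](c2ccccc2)(c2ccccc2)C(C)(C)C)[C@H](CCCO[Si](c2ccccc2)(c2ccccc2)C(C)(C)C)/C(=C(/C)CO[Si](c2ccccc2)(c2ccccc2)C(C)(C)C)CC[C@]1(C)O | intermediate
20 | (1S,2S,3R,4Z)-2-[(TBDPS-oxy)methyl]-3-[3-(TBDPS-oxy)propyl]-4-[1-(TBDPS-oxy)propan-2-ylidene]-2-(3-hydroxypropyl)-1-methylcyclohexan-1-ol | OCCC[C@@]1(CO[Si](c2ccccc2)(c2ccccc2)C(C)(C)C)[C@H](CCCO[Si](c2ccccc2)(c2ccccc2)C(C)(C)C)/C(=C(/C)CO[Si](c2ccccc2)(c2ccccc2)C(C)(C)C)CC[C@]1(C)O | intermediate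
21 | (1S,2S,3R,4Z)-2-[(TBDPS-oxy)methyl]-3-[3-(TBDPS-oxy)propyl]-4-[1-(TBDPS-oxy)propan-2-ylidene]-1-methyl-2-(3-oxopropyl)cyclohexan-1-ol | O=CCC[C@@]1(CO[Si](c2ccccc2)(c2ccccc2)C(C)(C)C)[C@H](CCCO[Si](c2ccccc2)(c2ccccc2)C(C)(C)C)/C(=C(/C)CO[Si](c2ccccc2)(c2ccccc2)C(C)(C)C)CC[C@]1(C)O | intermediate
22 | 2-(triphenyl-λ5-phosphanylidene)propanal | CC(C=O)=P(c1ccccc1)(c1ccccc1)c1ccccc1 | starting material
23 | (1S,2S,3R,4Z)-2-[(TBDPS-oxy)methyl]-3-[3-(TBDPS-oxy)propyl]-4-[1-(TBDPS-oxy)propan-2-ylidene]-1-methyl-2-[(3E)-4-methyl-5-oxopent-3-en-1-yl]cyclohexan-1-ol | O=C/C(C)=C/CC[C@@]1(CO[Si](c2ccccc2)(c2ccccc2)C(C)(C)C)[C@H](CCCO[Si](c2ccccc2)(c2ccccc2)C(C)(C)C)/C(=C(/C)CO[Si](c2ccccc2)(c2ccccc2)C(C)(C)C)CC[C@]1(C)O | intermediate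
24 | (2E)-1-bromo-3,7-dimethylocta-2,6-diene (geranyl bromide) | CC(C)=CCC/C(C)=C/CBr | starting material
25 | tributyl[(2E)-3,7-dimethylocta-2,6-dien-1-yl]phosphanium bromide | CC(C)=CCC/C(C)=C/C[P+](CCCC)(CCCC)CCCC.[Br-] | intermediate
26 | tributyl[(2E)-3,7-dimethylocta-2,6-dien-1-ylidene]-λ5-phosphane | CC(C)=CCC/C(C)=C/C=P(CCCC)(CCCC)CCCC | intermediate
27 | (1S,2S,3R,4Z)-2-[(TBDPS-oxy)methyl]-3-[3-(TBDPS-oxy)propyl]-4-[1-(TBDPS-oxy)propan-2-ylidene]-1-methyl-2-[(3E,5E,7E)-4,8,12-trimethyltrideca-3,5,7,11-tetraen-1-yl]cyclohexan-1-ol | CC(C)=CCC/C(C)=C/C=C/C(C)=C/CC[C@@]1(CO[Si](c2ccccc2)(c2ccccc2)C(C)(C)C)[C@H](CCCO[Si](c2ccccc2)(c2ccccc2)C(C)(C)C)/C(=C(/C)CO[Si](c2ccccc2)(c2ccccc2)C(C)(C)C)CC[C@]1(C)O | intermediate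
28 | (1S,2S,3R,4Z)-2-(hydroxymethyl)-4-(1-hydroxypropan-2-ylidene)-3-(3-hydroxypropyl)-1-methyl-2-[(3E,5E,7E)-4,8,12-trimethyltrideca-3,5,7,11-tetraen-1-yl]cyclohexan-1-ol | CC(C)=CCC/C(C)=C/C=C/C(C)=C/CC[C@@]1(CO)[C@H](CCCO)/C(=C(/C)CO)CC[C@]1(C)O | intermediate
29 | CNP0179699.2, (2Z)-2-[(2R,3S,4S)-4-hydroxy-3-(hydroxymethyl)-2-(3-hydroxypropyl)-4-methyl-3-[(3E,5E,7E)-4,8,12-trimethyltrideca-3,5,7,11-tetraen-1-yl]cyclohexylidene]propanal | CC(C)=CCC/C(C)=C/C=C/C(C)=C/CC[C@@]1(CO)[C@H](CCCO)/C(=C(/C)C=O)CC[C@]1(C)O | target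

**Step count and risks**

Total step count: 18. Longest linear sequence: 16 steps (steps 1–5 and 8–18).

Steps most likely to fail:

1. Step 8 (Proposed new method). The acylpalladium intermediate may lose carbon monoxide and aromatise the dienyl ring, the alkylzinc may couple at the alkenyl iodide and give oligomers, and zinc and halide salts from the first stage may divert the cationic Heck pathway and erode the choice between the enantiotopic alkenes. Fallback, from 7 and 11 back to 14: the alkylzinc iodide 12 is made as before and acylated with 11 under CuI catalysis, which avoids an acylpalladium species, and the keto alkenyl iodide 13 is isolated and purified. A separate Heck desymmetrisation of 13 with Pd2(dba)3, (R)-BINAP and Ag3PO4 in NMP then gives 14; both reactions are known types run as two discrete steps, and no compound outside the list arises (F0).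

2. Step 10. Diimide may discriminate poorly between the two ring-A alkenes, or reduce both. Fallback, from 15 back to 18: epoxidation with VO(acac)2 and t-BuOOH, directed by the tertiary hydroxyl to the homoallylic ring-A alkene, should give the 7,8-epoxide of 15 F1. Cleavage with H5IO6 in THF/H2O should give the (Z)-enal dialdehyde F2, which is reduced in the same flask with NaBH4/CeCl3 to the (Z)-allylic alcohol diol F3. Diimide then has only one disubstituted alkene to reduce and gives 18.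

3. Step 9. Methyl addition may show poor facial selectivity, or the hindered ketone may enolise. Fallback, from 14 back to 15: a Corey–Chaykovsky reaction with dimethylsulfoxonium methylide (Me3S(O)I, NaH, DMSO), whose reversible addition favours the equatorial C–C bond, should give the spiro-epoxide of 14 F4. Opening at the CH2 carbon with LiEt3BH gives 15.

**Further compounds**

F0 | step 8 | none | none
F1 | step 10 | 7,8-epoxide of 15, oxirane on the face of the tertiary hydroxyl | CC(C)(C)[Si](C)(C)OCCC[C@@]1([C@@H]3O[C@@H]3C=C2)[C@H]2/C(=C(/C)CO[Si](c4ccccc4)(c4ccccc4)C(C)(C)C)CC[C@]1(C)O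
F2 | step 10 | (1S,2R,3R,4Z)-4-[1-(TBDPS-oxy)propan-2-ylidene]-2-[3-(TBS-oxy)propyl]-2-formyl-1-methyl-3-[(1Z)-3-oxoprop-1-en-1-yl]cyclohexan-1-ol | CC(C)(C)[Si](C)(C)OCCC[C@@]1(C=O)[C@H](/C=C\C=O)/C(=C(/C)CO[Si](c2ccccc2)(c2ccccc2)C(C)(C)C)CC[C@]1(C)O
F3 | step 10 | (1S,2S,3R,4Z)-4-[1-(TBDPS-oxy)propan-2-ylidene]-2-[3-(TBS-oxy)propyl]-2-(hydroxymethyl)-3-[(1Z)-3-hydroxyprop-1-en-1-yl]-1-methylcyclohexan-1-ol | CC(C)(C)[Si](C)(C)OCCC[C@@]1(CO)[C@H](/C=C\CO)/C(=C(/C)CO[Si](c2ccccc2)(c2ccccc2)C(C)(C)C)CC[C@]1(C)O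
F4 | step 9 | spiro-epoxide of 14 at C-1, oxirane oxygen trans to the 8a side chain | CC(C)(C)[Si](C)(C)OCCC[C@@]1(C=CC=C2)[C@H]2/C(=C(/C)CO[Si](c3ccccc3)(c3ccccc3)C(C)(C)C)CC[C@]1(C4)O4
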